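**Retrosynthetic overview**
1. Pyranone ring C: disconnect O1–C8a as a dehydrogenative coupling of a ring-A C–H with an enol O–H, giving an open-chain 1,3-diaryl-1,3-diketone. Ring A (2,3,4,5-tetramethoxyphenyl) has a single free C–H, ortho to the carbonyl, so closure there can only give the 5,6,7,8-pattern.
2. Diketone: disconnect the CH2–C(=O) bond into a ring-A methyl ketone and a ring-B aroyl chloride (C-acylation by soft enolisation).
3. Ring-A ketone from Friedel–Crafts acetylation of 1,2,3,4-tetramethoxybenzene. Ring-B acid from syringic acid with the 4-OH masked as an acetate, which shields the phenol from oxidation, deactivates ring B and is removed in the flask of the last step.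
4. Rings A and B are bought as benzenes; ring C is the only ring formed, and it is formed last. Forward: 1 → 2; 3 → 4; 2 + 4 → (5) → 6 → (7) → 8.

Assumption: the target has no stereocentre or stereogenic axis, so the achiral compound itself is the required product; 1,2,3,4-tetramethoxybenzene is taken as a catalogue starting material.

**Step 1**
Reactants: 1 1,2,3,4-tetramethoxybenzene
Product: 2 1-(2,3,4,5-tetramethoxyphenyl)ethan-1-one
Conditions: Ac2O (1.5 equiv), Sc(OTf)3 (10 mol %), MeNO2, 50 °C
Reagents that add atoms: acetic anhydride, CC(=O)OC(C)=O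
Why: Friedel–Crafts acylation; the two free ring positions are equivalent and activated (ortho and para to OMe), the ketone product is deactivated towards a second acylation, and a catalytic metal triflate avoids the ortho-demethylation that stoichiometric AlCl3 causes.

**Step 2**
Reactants: 3 syringic acid (4-hydroxy-3,5-dimethoxybenzoic acid)
Product: 4 4-acetoxy-3,5-dimethoxybenzoic acid
Conditions: Ac2O (3 equiv), pyridine, rt; then H2O, dilute HCl work-up
Reagents that add atoms: acetic anhydride, CC(=O)OC(C)=O
Why: Phenol O-acetylation; the hindered but acidic syringyl OH is acylated cleanly and the free acid is recovered after the aqueous quench.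

**Step 3**
Reactants: 2 1-(2,3,4,5-tetramethoxyphenyl)ethan-1-one; 4 4-acetoxy-3,5-dimethoxybenzoic acid
Product: 6 4-[3-oxo-3-(2,3,4,5-tetramethoxyphenyl)propanoyl]-2,6-dimethoxyphenyl acetate (present mainly as the chelated enol), via 4-acetoxy-3,5-dimethoxybenzoyl chloride 5 (not isolated)
Conditions: 4, (COCl)2 (1.3 equiv), DMF (cat.), CH2Cl2, 0 °C → rt, evaporate; then 2, MgBr2·OEt2 (2.5 equiv), i-Pr2NEt (3 equiv), CH2Cl2, rt; 1 M HCl work-up
Reagents that add atoms: none
Why: Acid chloride formation followed by crossed Claisen-type C-acylation under soft enolisation; the Mg-chelated methyl ketone is deprotonated by the weak amine, the enolate is C-aroylated, the product is held as its magnesium diketonate (no second acylation), and the base is too weak to cleave the aryl acetate.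

**Step 4**
Reactants: 6 4-[3-oxo-3-(2,3,4,5-tetramethoxyphenyl)propanoyl]-2,6-dimethoxyphenyl acetate
Product: 8 4'-hydroxy-3',5,5',6,7,8-hexamethoxyflavone, via 4'-acetoxy-3',5,5',6,7,8-hexamethoxyflavone 7 (not isolated)
Conditions: 9-mesityl-3,6-di-tert-butyl-10-phenylacridinium BF4 (5 mol %), Co(dmgH)2(py)Cl (8 mol %), DCE–HFIP (4:1), 0.05 M, Ar, 450 nm LEDs, rt; then NH3 (7 M in MeOH), rt, 1 h
Reagents that add atoms: none
Why: Proposed new method: an acceptorless dehydrogenative aryl C–H/enol O–H coupling that closes the pyranone ring at O1–C8a. The excited acridinium (E*red about +2.0 V vs SCE) oxidises the tetramethoxyphenyl ring of 6 to its radical cation; this is the most electron-rich π-system, since ring B is deactivated by its acetoxy group. The enol oxygen on the ring-B side sits 1,6 to the only free ring-A position (C6–H, para to the 3-OMe, where the radical-cation coefficient is large) and adds there in a six-membered closure. The cyclohexadienyl radical loses H+ and is oxidised by the cobaloxime, which releases the two hydrogens as H2, so no chemical oxidant is present that could attack the diketone or the product; ammonia in methanol then cleaves the aryl acetate in the same flask. Closest known reaction type: acridinium/cobaloxime dehydrogenative lactonisation of biaryl-2-carboxylic acids and C–H etherification or amination of arene radical cations (also FeCl3- or DDQ-mediated oxidative C–O closure of α-aryl ketones to benzofurans), extended here to a β-diketone enol (a vinylogous acid), on which it has not been shown.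

**Compound list**
1 | 1,2,3,4-tetramethoxybenzene | COc1ccc(OC)c(OC)c1OC | starting material
2 | 1-(2,3,4,5-tetramethoxyphenyl)ethan-1-one | CC(=O)c1cc(OC)c(OC)c(OC)c1OC | intermediate
3 | syringic acid (4-hydroxy-3,5-dimethoxybenzoic acid) | COc1cc(C(=O)O)cc(OC)c1O | starting material
4 | 4-acetoxy-3,5-dimethoxybenzoic acid | COc1cc(C(=O)O)cc(OC)c1OC(C)=O | intermediate
5 | 4-acetoxy-3,5-dimethoxybenzoyl chloride | COc1cc(C(=O)Cl)cc(OC)c1OC(C)=O | intermediate (not isolated)
6 | 4-[3-oxo-3-(2,3,4,5-tetramethoxyphenyl)propanoyl]-2,6-dimethoxyphenyl acetate | COc1cc(C(=O)CC(=O)c2cc(OC)c(OC)c(OC)c2OC)cc(OC)c1OC(C)=O | intermediate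
7 | 4'-acetoxy-3',5,5',6,7,8-hexamethoxyflavone (2,6-dimethoxy-4-(5,6,7,8-tetramethoxy-4-oxo-4H-chromen-2-yl)phenyl acetate) | COc1cc(-c2cc(=O)c3c(OC)c(OC)c(OC)c(OC)c3o2)cc(OC)c1OC(C)=O | intermediate (not isolated)
8 | 4'-hydroxy-3',5,5',6,7,8-hexamethoxyflavone | COc1cc(-c2cc(=O)c3c(OC)c(OC)c(OC)c(OC)c3o2)cc(OC)c1O | target

**Totals**
Total step count: 4 (steps 1 and 2 run in parallel).
Longest linear sequence: 3 steps (1 → 2 → 6 → 8, or 3 → 4 → 6 → 8).

**Three steps most likely to fail**

Step 4 (the proposed new step). Possible failures: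
- ipso attack of the enol oxygen at C2–OMe of ring A with loss of methanol, which would give the 5-demethoxy flavone;
- attack on ring B instead of ring A;
- binding of the diketonate to cobalt, which would stall hydrogen evolution;
- slow closure, because the reacting conformer has to give up the enol hydrogen bond.

Fallback, known chemistry only; it sets out from 2 and comes back to the route at 8. Baeyer–Villiger oxidation of 2 (mCPBA, NaHCO3, CH2Cl2) gives 2,3,4,5-tetramethoxyphenyl acetate F1. Fries rearrangement (BF3·OEt2, AcOH, 80 °C) moves the acetyl group to the only free ring position and gives 1-(2-hydroxy-3,4,5,6-tetramethoxyphenyl)ethan-1-one F2. Claisen–Schmidt condensation (KOH, EtOH, rt) with bought 4-(benzyloxy)-3,5-dimethoxybenzaldehyde F3 gives the 2'-hydroxychalcone (E)-3-[4-(benzyloxy)-3,5-dimethoxyphenyl]-1-(2-hydroxy-3,4,5,6-tetramethoxyphenyl)prop-2-en-1-one F4. Oxidative cyclisation with I2 (cat.) in DMSO at 120 °C forms the ring C–O bond by oxa-Michael addition of the pre-installed phenol and gives 4'-benzyloxy-3',5,5',6,7,8-hexamethoxyflavone F5. Hydrogenolysis (H2, Pd/C, EtOAc, rt) then gives 8.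

Step 3. Possible failures: O-acylation of the enolate instead of C-acylation, or sluggish reaction of the ortho-substituted ketone.

Fallback, aldol and oxidation instead of acylation; it sets out from 2 and comes back at 6. Ketone 2 is silylated (TMSOTf, Et3N, CH2Cl2, 0 °C) to trimethyl{[1-(2,3,4,5-tetramethoxyphenyl)ethenyl]oxy}silane F6. Mukaiyama aldol addition (BF3·OEt2, CH2Cl2, −78 °C) to bought 4-formyl-2,6-dimethoxyphenyl acetate F7 gives racemic 4-[1-hydroxy-3-oxo-3-(2,3,4,5-tetramethoxyphenyl)propyl]-2,6-dimethoxyphenyl acetate F8; its stereocentre is removed in the next operation. Dess–Martin periodinane (CH2Cl2, rt) oxidises the β-hydroxy ketone to 6.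

Step 1. Possible failures: low turnover of the triflate catalyst by product binding, or ortho-demethylation if a stronger acid has to be used.

Fallback, nucleophilic arene instead of electrophilic substitution; it sets out from 1 and comes back at 2. Directed ortho-lithiation of 1 (n-BuLi, TMEDA, THF, 0 °C; both ring hydrogens are equivalent and ortho to OMe) gives (2,3,4,5-tetramethoxyphenyl)lithium F9. This is acylated with N-methoxy-N-methylacetamide (−78 °C → rt, then aqueous HCl) to give 2 without over-addition.

**Further compounds**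
F1 | step 4 | 2,3,4,5-tetramethoxyphenyl acetate | CC(=O)Oc1cc(OC)c(OC)c(OC)c1OC
F2 | step 4 | 1-(2-hydroxy-3,4,5,6-tetramethoxyphenyl)ethan-1-one | CC(=O)c1c(O)c(OC)c(OC)c(OC)c1OC
F3 | step 4 | 4-(benzyloxy)-3,5-dimethoxybenzaldehyde | COc1cc(C=O)cc(OC)c1OCc1ccccc1
F4 | step 4 | (E)-3-[4-(benzyloxy)-3,5-dimethoxyphenyl]-1-(2-hydroxy-3,4,5,6-tetramethoxyphenyl)prop-2-en-1-one | COc1cc(/C=C/C(=O)c2c(O)c(OC)c(OC)c(OC)c2OC)cc(OC)c1OCc1ccccc1
F5 | step 4 | 4'-benzyloxy-3',5,5',6,7,8-hexamethoxyflavone | COc1cc(-c2cc(=O)c3c(OC)c(OC)c(OC)c(OC)c3o2)cc(OC)c1OCc1ccccc1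
F6 | step 3 | trimethyl{[1-(2,3,4,5-tetramethoxyphenyl)ethenyl]oxy}silane | C=C(O[Si](C)(C)C)c1cc(OC)c(OC)c(OC)c1OC
F7 | step 3 | 4-formyl-2,6-dimethoxyphenyl acetate | COc1cc(C=O)cc(OC)c1OC(C)=O
F8 | step 3 | racemic 4-[1-hydroxy-3-oxo-3-(2,3,4,5-tetramethoxyphenyl)propyl]-2,6-dimethoxyphenyl acetate | COc1cc(C(O)CC(=O)c2cc(OC)c(OC)c(OC)c2OC)cc(OC)c1OC(C)=O
F9 | step 1 | (2,3,4,5-tetramethoxyphenyl)lithium | [Li]c1cc(OC)c(OC)c(OC)c1OC
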